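**Retrosynthetic overview**

1. Target numbering: C1 = C(CH3)(CH=CHBr), C2 = CHBr, C3 = CH2, C4 = CHCl, C5 = C(CH3)Cl, C6 = CH2; C1′ and C2′ are the alkenyl carbons. End game: C2′–Br by ozonolysis/Takai olefination of a vinyl group, C5–Cl by Markovnikov HCl addition to an exocyclic C5 methylene, C4–Cl by SN2 inversion of an allylic alcohol derived from the C4=C5 epoxide.
2. Key disconnection: the C4=C5 olefin of (4S,5S)-4-bromo-5-ethenyl-1,5-dimethylcyclohex-1-ene. The six-membered ring is closed at C4–C5 by ring-rearrangement metathesis of an isomeric cyclopentene, whose ring opens in the same operation.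
3. Enabling feature: the quaternary C1 carries both C1′ and the C6–C5 arm, so C1′ and C4 can be stored as the olefin of a cyclopentene ring C1–C2–C3–C4=C1′ with a methallyl group (C6, C5, its CH3 and a =CH2) on C1. Ring-opening at C4=C1′ turns C1′ into the vinyl group and passes C4 on to C5.
4. The cyclopentene comes from 2-methylcyclopentane-1,3-dione: C-methallylation, CBS desymmetrisation (sets C1 and the C2 carbinol), bromide displacement with inversion (C2–Br), ketone to olefin through the enol triflate.
5. Ring order: the five-membered carbocycle is present from the start; the six-membered ring is formed second, in the key step.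

Key step: step 6

Remark: the sense of step 2 is taken from the usual model of the oxazaborolidine reduction with the quaternary carbon as the large substituent; atom numbers in the Why lines are those of the target as defined above.

**Step 1**
Reactants: 1 2-methylcyclopentane-1,3-dione; 2 3-chloro-2-methylprop-1-ene (methallyl chloride)
Product: 3 2-methyl-2-(2-methylprop-2-en-1-yl)cyclopentane-1,3-dione
Conditions: NaOH (1 M aq), n-Bu4NI (cat.), rt
Reagents that add atoms: none
Why: C-alkylation of the 1,3-diketone enolate by SN2 at the allylic chloride in water should give the achiral 2,2-disubstituted dione, with no stereocentre formed.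

**Step 2**
Reactants: 3 2-methyl-2-(2-methylprop-2-en-1-yl)cyclopentane-1,3-dione
Product: 4 (2R,3R)-3-hydroxy-2-methyl-2-(2-methylprop-2-en-1-yl)cyclopentan-1-one
Conditions: (S)-1-methyl-3,3-diphenyltetrahydro-1H,3H-pyrrolo[1,2-c][1,3,2]oxazaborole [(S)-Me-CBS, 20 mol %], catecholborane, PhMe, −60 °C
Reagents that add atoms: none
Why: Corey–Bakshi–Shibata reduction desymmetrises the prochiral dione: the S catalyst should give the R carbinol and reduce the carbonyl whose reacting face is anti to the larger methallyl group, which sets C2–O (cis to methallyl) and the quaternary C1 together.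

**Step 3**
Reactants: 4 (2R,3R)-3-hydroxy-2-methyl-2-(2-methylprop-2-en-1-yl)cyclopentan-1-one
Product: 6 (2S,3S)-3-bromo-2-methyl-2-(2-methylprop-2-en-1-yl)cyclopentan-1-one, via keto triflate 5 (not isolated)
Conditions: Tf2O, 2,6-lutidine, CH2Cl2, −78 °C; then LiBr, THF, −78 to 0 °C
Reagents that add atoms: lithium bromide [Li+].[Br-]; trifluoromethanesulfonic anhydride O=S(=O)(OS(=O)(=O)C(F)(F)F)C(F)(F)F (its atoms stay in 5 only)
Why: SN2 displacement of the secondary triflate by bromide with inversion should place Br trans to methallyl; the β-carbonyl disfavours ionisation, the quaternary α-carbon excludes E1cB loss, and bromide enters past the smaller methyl group.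

**Step 4**
Reactants: 6 (2S,3S)-3-bromo-2-methyl-2-(2-methylprop-2-en-1-yl)cyclopentan-1-one
Product: 7 (4S,5S)-4-bromo-5-methyl-5-(2-methylprop-2-en-1-yl)cyclopent-1-en-1-yl trifluoromethanesulfonate
Conditions: KN(SiMe3)2, THF, −78 °C; then N-(5-chloropyridin-2-yl)bis(trifluoromethanesulfonyl)imide, −78 °C
Reagents that add atoms: N-(5-chloropyridin-2-yl)bis(trifluoromethanesulfonyl)imide FC(F)(F)S(=O)(=O)N(c1ccc(Cl)cn1)S(=O)(=O)C(F)(F)F
Why: Enol triflate formation: the ketone can enolise only toward its single α-CH2, and O-triflation at −78 °C should be faster than transannular displacement of the γ-bromide.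

**Step 5**
Reactants: 7 (4S,5S)-4-bromo-5-methyl-5-(2-methylprop-2-en-1-yl)cyclopent-1-en-1-yl trifluoromethanesulfonate
Product: 8 (3S,4S)-4-bromo-3-methyl-3-(2-methylprop-2-en-1-yl)cyclopent-1-ene
Conditions: Pd(OAc)2 (5 mol %), PPh3 (10 mol %), HCO2H, n-Bu3N, DMF, 60 °C
Reagents that add atoms: none
Why: Palladium-catalysed formate reduction of the enol triflate replaces OTf by H, and zerovalent palladium should not insert into the hindered secondary C–Br bond under these conditions.

**Step 6**
Reactants: 8 (3S,4S)-4-bromo-3-methyl-3-(2-methylprop-2-en-1-yl)cyclopent-1-ene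
Product: 9 (4S,5S)-4-bromo-5-ethenyl-1,5-dimethylcyclohex-1-ene
Conditions: second-generation Hoveyda–Grubbs catalyst RuCl2(H2IMes)(=CH-C6H4-2-OiPr) (5 mol %), ethylene (1 atm), PhMe (0.01 M), 60 °C
Reagents that add atoms: none
Why: The ruthenium alkylidene opens the strained cyclopentene by [2+2] cycloaddition/cycloreversion with the metal on C4 and the methylene on the hindered C1′, which thereby becomes the vinyl group on C1; the C4 alkylidene then closes the six-membered ring onto the 1,1-disubstituted olefin of the methallyl arm (ring-closing metathesis through a second metallacyclobutane), forming C4=C5 and releasing Ru=CH2, which carries the chain. The closest known reaction type is ring-rearrangement metathesis (ring-opening/ring-closing metathesis) of cycloalkenes that bear an olefinic side chain on an allylic carbon. No stereocentre is made or touched: C1 and C2 are carried over from 8, and the fully substituted C1 in the tether favours closure. The step needs direction toward the cyclohexene and away from re-closure to the cyclopentene or oligomers; this should be secured by the loss of cyclopentene strain and by the low reactivity of both product olefins (a trisubstituted ring olefin and a vinyl group on a quaternary carbon) toward the catalyst, with ethylene and high dilution suppressing oligomerisation.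

**Step 7**
Reactants: 9 (4S,5S)-4-bromo-5-ethenyl-1,5-dimethylcyclohex-1-ene
Product: 10 (1R,3S,4S,6S)-4-bromo-3-ethenyl-1,3-dimethyl-7-oxabicyclo[4.1.0]heptane
Conditions: mCPBA, NaHCO3, CH2Cl2, 0 °C
Reagents that add atoms: 3-chloroperbenzoic acid OOC(=O)c1cccc(Cl)c1
Why: Prilezhaev epoxidation should take the electron-rich trisubstituted ring olefin and leave the vinyl group; the face cis to vinyl and bromine is screened in both half-chair conformers (axial vinyl over C5 in one, axial bromine over C4 in the other), so oxygen should add trans to them.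

**Step 8**
Reactants: 10 (1R,3S,4S,6S)-4-bromo-3-ethenyl-1,3-dimethyl-7-oxabicyclo[4.1.0]heptane
Product: 11 (1S,4S,5S)-5-bromo-4-ethenyl-4-methyl-2-methylidenecyclohexan-1-ol
Conditions: lithium 2,2,6,6-tetramethylpiperidide, Et2AlCl (gives Et2Al–TMP in the flask), PhMe, 0 °C
Reagents that add atoms: none
Why: Aluminium-amide isomerisation of an epoxide to an allylic alcohol: syn β-elimination within the aluminium-bound epoxide should take the least hindered proton (the C5 methyl group), giving the exocyclic olefin and leaving the C4–O bond and its configuration untouched.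

**Step 9**
Reactants: 11 (1S,4S,5S)-5-bromo-4-ethenyl-4-methyl-2-methylidenecyclohexan-1-ol
Product: 12 (1S,2S,4R)-2-bromo-4-chloro-1-ethenyl-1-methyl-5-methylidenecyclohexane
Conditions: PPh3, hexachloroacetone, CH2Cl2, 0 °C
Reagents that add atoms: hexachloroacetone ClC(Cl)(Cl)C(=O)C(Cl)(Cl)Cl
Why: Appel-type chlorodehydroxylation: chloride should attack the axial alkoxyphosphonium ion by SN2 with inversion and without allylic transposition, which sets C4–Cl cis to vinyl and bromine while the neighbouring C5 is sp2 and unhindering.

**Step 10**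
Reactants: 12 (1S,2S,4R)-2-bromo-4-chloro-1-ethenyl-1-methyl-5-methylidenecyclohexane
Product: 13 (1S,2S,4R,5S)-2-bromo-4,5-dichloro-1-ethenyl-1,5-dimethylcyclohexane
Conditions: HCl (g), CH2Cl2, −78 to −20 °C
Reagents that add atoms: hydrogen chloride Cl
Why: Markovnikov hydrochlorination through the tertiary C5 cation: chloride should enter axially on the chair that keeps both methyl groups equatorial, which is also the more stable C5 epimer, giving C5–Cl cis to C4–Cl, and the equatorial C4–Cl cannot bridge to the cation.

**Step 11**
Reactants: 13 (1S,2S,4R,5S)-2-bromo-4,5-dichloro-1-ethenyl-1,5-dimethylcyclohexane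
Product: 15 (1S,2S,4R,5S)-2-bromo-4,5-dichloro-1,5-dimethylcyclohexane-1-carbaldehyde, via ozonide 14 (not isolated)
Conditions: O3, CH2Cl2, −78 °C; then PPh3, −78 °C to rt
Reagents that add atoms: ozone [O-][O+]=O
Why: Ozonolysis of the only remaining olefin with reductive work-up should give the non-enolisable aldehyde on the quaternary carbon, alkyl halides being inert to ozone.

**Step 12**
Reactants: 15 (1S,2S,4R,5S)-2-bromo-4,5-dichloro-1,5-dimethylcyclohexane-1-carbaldehyde
Product: 16 (1S,2S,4R,5S)-2-bromo-1-[(E)-2-bromoethenyl]-4,5-dichloro-1,5-dimethylcyclohexane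
Conditions: CrBr2, CHBr3, THF, 0 °C to rt
Reagents that add atoms: bromoform BrC(Br)Br
Why: Takai olefination: the geminal dichromium species from bromoform should add to the aldehyde and eliminate to the (E)-alkenyl bromide; CrBr2 avoids halogen exchange, and divalent chromium should not reduce the unactivated alkyl chlorides or the hindered bromide at this temperature.

**Compound list**

1 | 2-methylcyclopentane-1,3-dione | CC1C(=O)CCC1=O | starting material
2 | 3-chloro-2-methylprop-1-ene | CC(=C)CCl | starting material
3 | 2-methyl-2-(2-methylprop-2-en-1-yl)cyclopentane-1,3-dione | CC(=C)CC1(C)C(=O)CCC1=O | intermediate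
4 | (2R,3R)-3-hydroxy-2-methyl-2-(2-methylprop-2-en-1-yl)cyclopentan-1-one | CC(=C)C[C@@]1(C)C(=O)CC[C@H]1O | intermediate
5 | (1R,2R)-2-methyl-2-(2-methylprop-2-en-1-yl)-3-oxocyclopentyl trifluoromethanesulfonate | CC(=C)C[C@@]1(C)C(=O)CC[C@H]1OS(=O)(=O)C(F)(F)F | intermediate
6 | (2S,3S)-3-bromo-2-methyl-2-(2-methylprop-2-en-1-yl)cyclopentan-1-one | CC(=C)C[C@@]1(C)C(=O)CC[C@@H]1Br | intermediate
7 | (4S,5S)-4-bromo-5-methyl-5-(2-methylprop-2-en-1-yl)cyclopent-1-en-1-yl trifluoromethanesulfonate | CC(=C)C[C@@]1(C)C(OS(=O)(=O)C(F)(F)F)=CC[C@@H]1Br | intermediate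
8 | (3S,4S)-4-bromo-3-methyl-3-(2-methylprop-2-en-1-yl)cyclopent-1-ene | CC(=C)C[C@@]1(C)C=CC[C@@H]1Br | intermediate
9 | (4S,5S)-4-bromo-5-ethenyl-1,5-dimethylcyclohex-1-ene | CC1=CC[C@H](Br)[C@](C)(C=C)C1 | intermediate
10 | (1R,3S,4S,6S)-4-bromo-3-ethenyl-1,3-dimethyl-7-oxabicyclo[4.1.0]heptane | C[C@]12O[C@H]1C[C@H](Br)[C@](C)(C=C)C2 | intermediate
11 | (1S,4S,5S)-5-bromo-4-ethenyl-4-methyl-2-methylidenecyclohexan-1-ol | C=C1C[C@@](C)(C=C)[C@@H](Br)C[C@@H]1O | intermediate
12 | (1S,2S,4R)-2-bromo-4-chloro-1-ethenyl-1-methyl-5-methylidenecyclohexane | C=C1C[C@@](C)(C=C)[C@@H](Br)C[C@H]1Cl | intermediate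
13 | (1S,2S,4R,5S)-2-bromo-4,5-dichloro-1-ethenyl-1,5-dimethylcyclohexane | C[C@]1(Cl)C[C@@](C)(C=C)[C@@H](Br)C[C@H]1Cl | intermediate
14 | (1S,2S,4R,5S)-2-bromo-4,5-dichloro-1,5-dimethyl-1-(1,2,4-trioxolan-3-yl)cyclohexane (both epimers at the trioxolane carbon) | C[C@]1(Cl)C[C@@](C)(C2OCOO2)[C@@H](Br)C[C@H]1Cl | intermediate
15 | (1S,2S,4R,5S)-2-bromo-4,5-dichloro-1,5-dimethylcyclohexane-1-carbaldehyde | C[C@]1(Cl)C[C@@](C)(C=O)[C@@H](Br)C[C@H]1Cl | intermediate
16 | (1S,2S,4R,5S)-2-bromo-1-[(E)-2-bromoethenyl]-4,5-dichloro-1,5-dimethylcyclohexane | C[C@]1(Cl)C[C@@](C)(/C=C/Br)[C@@H](Br)C[C@H]1Cl | target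

Total step count: 12. Longest linear sequence: 12 steps (from 1).

**Steps most likely to fail**

Step 3. Substitution at the secondary carbon next to the quaternary centre may be outrun by elimination of triflic acid or by ionisation followed by a 1,2-alkyl shift. The fallback makes the C–Br bond and the quaternary carbon together by a bromonium-induced semipinacol rearrangement. It sets out from 2 and uses 2-methylcyclopent-2-en-1-one F1. Compound 2 is converted through its Grignard reagent and SnCl4 into tetrakis(2-methylprop-2-en-1-yl)stannane F2. Ti(OiPr)4/H8-BINOL-catalysed 1,2-addition of F2 to F1, with the BINOL antipode that leads to the S carbinol, should give (1S)-2-methyl-1-(2-methylprop-2-en-1-yl)cyclopent-2-en-1-ol F3. NBS in CH2Cl2 at −20 °C should then place bromine on the ring olefin from the hydroxyl face while the methallyl group migrates suprafacially from the carbinol carbon to the neighbouring olefinic carbon on the other face. This should give bromo ketone 6 directly with Br trans to methallyl, where the route is rejoined.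

Step 7. Oxygen transfer from the peracid may show poor facial selectivity, because the preference rests only on the conformational screening of one face. The fallback uses a stereoelectronically controlled opening and a later inversion; it sets out from 9. NBS in aqueous acetone should give (1S,2S,4S,5S)-2,4-dibromo-5-ethenyl-1,5-dimethylcyclohexan-1-ol F4 by trans-diaxial (Fürst–Plattner) opening of the bromonium ion by water at the tertiary carbon. K2CO3 in MeOH should close it to (1S,3S,4S,6R)-4-bromo-3-ethenyl-1,3-dimethyl-7-oxabicyclo[4.1.0]heptane F5, the epoxide on the face cis to vinyl and bromine. The aluminium amide of step 8 should give (1R,4S,5S)-5-bromo-4-ethenyl-4-methyl-2-methylidenecyclohexan-1-ol F6. Mitsunobu inversion (4-nitrobenzoic acid, PPh3, diisopropyl azodicarboxylate) should give (1S,4S,5S)-5-bromo-4-ethenyl-4-methyl-2-methylidenecyclohexyl 4-nitrobenzoate F7, and methanolysis (K2CO3, MeOH) returns the route to 11.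

Step 10. Protonation of the olefin is slowed by the allylic chlorine, so ionisation of the allylic C4–Cl bond (transposition to the primary allylic chloride or loss of configuration at C4) may compete. The fallback replaces the ionic addition by a radical Markovnikov hydrochlorination; it sets out from 12 and comes back at 13 with no new compound. With Co(BF4)2·6H2O and a salen-type ligand (catalytic), PhSiH3 and TsCl in EtOH at rt, a cobalt hydride should transfer a hydrogen atom to the CH2 terminus of the 1,1-disubstituted olefin. The tertiary C5 radical should then take chlorine from TsCl along the axial direction. No acid and no cation are involved, and the more substituted olefin should react before the hindered vinyl group.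

**Further compounds**

F1 | step 3 | 2-methylcyclopent-2-en-1-one | CC1=CCCC1=O
F2 | step 3 | tetrakis(2-methylprop-2-en-1-yl)stannane | CC(=C)C[Sn](CC(C)=C)(CC(C)=C)CC(C)=C
F3 | step 3 | (1S)-2-methyl-1-(2-methylprop-2-en-1-yl)cyclopent-2-en-1-ol | CC(=C)C[C@@]1(O)CCC=C1C
F4 | step 7 | (1S,2S,4S,5S)-2,4-dibromo-5-ethenyl-1,5-dimethylcyclohexan-1-ol | C[C@]1(O)C[C@@](C)(C=C)[C@@H](Br)C[C@@H]1Br
F5 | step 7 | (1S,3S,4S,6R)-4-bromo-3-ethenyl-1,3-dimethyl-7-oxabicyclo[4.1.0]heptane | C[C@@]12O[C@@H]1C[C@H](Br)[C@](C)(C=C)C2
F6 | step 7 | (1R,4S,5S)-5-bromo-4-ethenyl-4-methyl-2-methylidenecyclohexan-1-ol | C=C1C[C@@](C)(C=C)[C@@H](Br)C[C@H]1O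
F7 | step 7 | (1S,4S,5S)-5-bromo-4-ethenyl-4-methyl-2-methylidenecyclohexyl 4-nitrobenzoate | C=C1C[C@@](C)(C=C)[C@@H](Br)C[C@@H]1OC(=O)c1ccc(cc1)[N+](=O)[O-]
F0 | step 10 | none | none
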